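1. The pitfall is to scale target with the charge of coupling partner: larch holds a third of what birch holds, and it need not give a third of the target.

| flask | starting material | second substrate | coupling partner | precatalyst | remark | time |
|---|---|---|---|---|---|---|
| teal | 0.40 M | 1.5 equiv | 0.70 equiv | 20 mol% | run made earlier |  |
| blue | 0.80 M | 1 equiv | 0.70 equiv | 20 mol% | run made earlier |  |
| larch | 0.40 M | 1.00 equiv | 0.230 equiv | 20 mol% |  | 40 min |
| birch | 0.40 M | 1.00 equiv | 0.700 equiv | 20 mol% |  | 40 min |

| run | time / min | target / % |
|---|---|---|
| teal | 1.00 | 0 |
| teal | 2.50 | 0.3 |
| teal | 3.00 | 0.1 |
| teal | 5.00 | 0.4 |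
| teal | 6.00 | 0.9 |
| teal | 8.00 | 0.8 |
| blue | 0.667 | 0 |
| blue | 1.00 | 0.2 |
| blue | 1.33 | 0 |
| blue | 2.50 | 0.2 |
| blue | 3.00 | 0.5 |
| blue | 5.00 | 2.0 |
| blue | 8.00 | 4.3 |

(standard deviation of a reading: 0.3 percentage points)

- the earlier runs were read with a standard deviation of 0.3 percentage points
- steps thought possible: coupling partner + catalyst intermediate B -> free catalyst + second product; coupling partner + catalyst intermediate A -> free catalyst + target; second substrate + free catalyst <-> catalyst intermediate B; coupling partner + precatalyst -> free catalyst + spent reagent; starting material + free catalyst <-> catalyst intermediate A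

- the flask that ends with the higher amount of target, in percent of the starting material charged, or "neither" when 2 percentage points or less lies between them (larch / birch / neither)
- final target, as a percentage of the starting material charged, in larch
- final target, as a percentage of the starting material charged, in birch

2. Larch and birch differ in the coupling partner charge, 0.230 equiv against 0.700 equiv. Coupling partner is the limiting reagent in both, at less than the second substrate. So I reckon with the ratio of these two amounts.

3. The blue run bends upward: it reads 2.0% at 5.00 min and 4.3% at 8.00 min, a factor of 2.15 for 1.60 times the time, and a square law gives 2.56.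

4. Along the route to target the possible steps use coupling partner twice: it frees catalyst from precatalyst, then it turns catalyst intermediate A into target. A further possible step spends it on catalyst intermediate B, giving second product. So early on I expect target to follow the square of charge times time.

5. At equal time I therefore take G = 9.26, the square of the ratio of two coupling partner charges, as my expected birch-to-larch ratio of target.

6. The forecast says birch, with 2.2% in larch and 15% in birch. It starts from “about one-ninth the rate”, but its printed values stand a factor of 6.82 apart, below my G.

    coupling partner + catalyst intermediate B → free catalyst + second product (k = 18.0 M⁻¹ min⁻¹)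
    coupling partner + catalyst intermediate A → free catalyst + target (k = 1.02 M⁻¹ min⁻¹)
    second substrate + free catalyst ⇌ catalyst intermediate B (K = 18.1 M⁻¹, k = 0.889 M⁻¹ min⁻¹)
    coupling partner + precatalyst → free catalyst + spent reagent (k = 0.0562 M⁻¹ min⁻¹)
    starting material + free catalyst ⇌ catalyst intermediate A (K = 4.49 M⁻¹, k = 1.51 M⁻¹ min⁻¹)

7. The flasks give 2.14% in larch and 14.3% in birch, a ratio of 6.68, below G of 9.26. A neighbour of larch, charged with 0.580 equiv of coupling partner and otherwise unchanged, takes G times the square of its charge over birch's, which is 6.36 over larch, or 13.6%. That neighbour ends at 10.7%, 5.00 times larch.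

The numbers in the tables stem from a simulated flask for substances that don't exist.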